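**Retrosynthetic overview**
1. Target ⇒ desilylation, oxirane closure (C4–O attacks C5, inversion at C5) and Mitsunobu esterification (inversion at C8) ⇒ macrocyclic 8α-alcohol carrying a 4,5-acetonide.
2. Ten-membered ring ⇒ C7–C8 bond: light-driven, chromium-catalysed allylation of a C8 aldehyde by a tethered 3-(bromomethyl)butenolide (sets C7 and C8).
3. Butenolide ⇒ C6–C7 bond: Felkin-controlled chromium/nickel alkenylation of a dioxolane aldehyde with a (Z)-β-iodoacrylate, lactonising in the flask (sets C6).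
4. Dioxolane aldehyde ⇒ chelation-controlled MeMgBr addition (sets C4) to a ketone made by C2–C3 enolate alkylation with a (Z)-enynyl bromide; the alkyne is the masked C8 aldehyde.
5. All chirality comes from methyl (S)-2,3-O-isopropylideneglycerate (L-serine series, becomes C5); ring order: lactone, then ten-membered carbocycle, then oxirane.

Assumption: positions are given in germacrane numbering (C1 to C15, lactone carbonyl C12, exocyclic methylene C13), and 4CzIPN means 2,4,5,6-tetra(carbazol-9-yl)isophthalonitrile.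

**Step 1**
Reactants: 1 (2Z)-3-methylpent-2-en-4-yn-1-ol
Product: 2 (3Z)-5-bromo-3-methylpent-3-en-1-yne
Conditions: PBr3 (0.4 equiv), pyridine (cat.), Et2O, −20 to 0 °C
Reagents that add atoms: phosphorus tribromide, BrP(Br)Br
Why: Bromination of a primary allylic alcohol with PBr3 (SN2) keeps the purchased (Z)-trisubstituted alkene, which becomes the (Z)-1(10) alkene of the target.

**Step 2**
Reactants: 3 methyl (4S)-2,2-dimethyl-1,3-dioxolane-4-carboxylate
Product: 5 1-[(4S)-2,2-dimethyl-1,3-dioxolan-4-yl]ethan-1-one, via Weinreb amide 4 (not isolated)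
Conditions: MeNH(OMe)·HCl, i-PrMgCl, THF, −20 °C; then MeMgBr, −20 to 0 °C; aq. NH4Cl
Reagents that add atoms: methylmagnesium bromide, C[Mg]Br
Why: Weinreb ketone synthesis in one pot stops cleanly at the methyl ketone and leaves the purchased stereocentre (future C5) untouched.

**Step 3**
Reactants: 5 1-[(4S)-2,2-dimethyl-1,3-dioxolan-4-yl]ethan-1-one; 2 (3Z)-5-bromo-3-methylpent-3-en-1-yne
Product: 6 (4Z)-1-[(4S)-2,2-dimethyl-1,3-dioxolan-4-yl]-5-methylhept-4-en-6-yn-1-one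
Conditions: LiN(i-Pr)2, THF, −78 °C; then 2, DMPU, −78 to −30 °C
Reagents that add atoms: none
Why: Kinetic enolate alkylation (deprotonation on the methyl side, SN2 on the allylic bromide) forms the C2–C3 bond without enolising the α-alkoxy stereocentre or moving the (Z)-alkene.

**Step 4**
Reactants: 6 (4Z)-1-[(4S)-2,2-dimethyl-1,3-dioxolan-4-yl]-5-methylhept-4-en-6-yn-1-one
Product: 7 (2R,5Z)-2-[(4S)-2,2-dimethyl-1,3-dioxolan-4-yl]-6-methyloct-5-en-7-yn-2-ol
Conditions: MeMgBr (2.2 equiv), CH2Cl2/Et2O, −78 °C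
Reagents that add atoms: methylmagnesium bromide, C[Mg]Br
Why: Cram-chelate Grignard addition, in which magnesium bridges the carbonyl oxygen and the α-oxygen of the dioxolane and methyl enters from the face of the α-hydrogen, sets C4 as (R).

**Step 5**
Reactants: 7 (2R,5Z)-2-[(4S)-2,2-dimethyl-1,3-dioxolan-4-yl]-6-methyloct-5-en-7-yn-2-ol
Product: 8 {(4S,5R)-2,2,5-trimethyl-5-[(3Z)-4-methylhex-3-en-5-yn-1-yl]-1,3-dioxolan-4-yl}methanol
Conditions: p-TsOH·H2O (5 mol%), acetone, 23 °C (equilibration, 7 recycled)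
Reagents that add atoms: none
Why: Acid-catalysed acetonide migration (thermodynamic transketalisation) moves the ketal onto the tertiary/secondary diol and frees the primary alcohol without breaking any C–O bond at a stereocentre.

**Step 6**
Reactants: 8 {(4S,5R)-2,2,5-trimethyl-5-[(3Z)-4-methylhex-3-en-5-yn-1-yl]-1,3-dioxolan-4-yl}methanol
Product: 9 (4R,5R)-2,2,5-trimethyl-5-[(3Z)-4-methylhex-3-en-5-yn-1-yl]-1,3-dioxolane-4-carbaldehyde
Conditions: Dess–Martin periodinane, NaHCO3, CH2Cl2, 0 to 23 °C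
Reagents that add atoms: none
Why: Buffered Dess–Martin oxidation gives the α-alkoxy aldehyde under neutral conditions, so the α-centre does not epimerise (the descriptor changes only because CHO outranks the ring carbon).

**Step 7**
Reactants: 10 methyl prop-2-ynoate
Product: 11 methyl (2Z)-2-(hydroxymethyl)-3-iodoprop-2-enoate
Conditions: MgI2, paraformaldehyde, CH2Cl2, 0 to 23 °C
Reagents that add atoms: formaldehyde (from paraformaldehyde), C=O; magnesium diiodide, I[Mg]I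
Why: In this β-iodo Morita–Baylis–Hillman reaction iodide adds to the propiolate, the iodoallenolate traps formaldehyde, and the kinetic (Z)-isomer places iodine cis to the ester as needed for lactonisation.

**Step 8**
Reactants: 9 (4R,5R)-2,2,5-trimethyl-5-[(3Z)-4-methylhex-3-en-5-yn-1-yl]-1,3-dioxolane-4-carbaldehyde; 11 methyl (2Z)-2-(hydroxymethyl)-3-iodoprop-2-enoate
Product: 13 (5S)-3-(hydroxymethyl)-5-{(4S,5R)-2,2,5-trimethyl-5-[(3Z)-4-methylhex-3-en-5-yn-1-yl]-1,3-dioxolan-4-yl}furan-2(5H)-one, via hydroxy ester 12 (not isolated)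
Conditions: CrCl2 (4 equiv), NiCl2 (2 mol%), DMF, 23 °C; aq. NH4Cl
Reagents that add atoms: none
Why: In this Nozaki–Hiyama–Kishi alkenylation the alkenylchromium attacks in the polar Felkin–Anh sense (anti to the ring C5–O bond, past H5), which sets C6 as (S), and the cis γ-hydroxy enoate closes to the butenolide on work-up.

**Step 9**
Reactants: 13 (5S)-3-(hydroxymethyl)-5-{(4S,5R)-2,2,5-trimethyl-5-[(3Z)-4-methylhex-3-en-5-yn-1-yl]-1,3-dioxolan-4-yl}furan-2(5H)-one
Product: 15 (3Z)-6-{(4R,5S)-5-[(2S)-4-(hydroxymethyl)-5-oxo-2,5-dihydrofuran-2-yl]-2,2,4-trimethyl-1,3-dioxolan-4-yl}-3-methylhex-3-enal, via alkenylborane 14 (not isolated)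
Conditions: Cy2BH (2.3 equiv), THF, 0 °C; then 30% H2O2, pH 7 phosphate buffer, 0 °C
Reagents that add atoms: hydrogen peroxide, OO
Why: Hydroboration–oxidation with a hindered dialkylborane is selective for the terminal alkyne (boron on the terminal carbon), and buffered oxidation releases the β,γ-unsaturated aldehyde without moving the (Z)-alkene into conjugation.

**Step 10**
Reactants: 15 (3Z)-6-{(4R,5S)-5-[(2S)-4-(hydroxymethyl)-5-oxo-2,5-dihydrofuran-2-yl]-2,2,4-trimethyl-1,3-dioxolan-4-yl}-3-methylhex-3-enal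
Product: 16 (3Z)-6-{(4R,5S)-5-[(2S)-4-(bromomethyl)-5-oxo-2,5-dihydrofuran-2-yl]-2,2,4-trimethyl-1,3-dioxolan-4-yl}-3-methylhex-3-enal
Conditions: PPh3, N-bromosuccinimide (premixed), CH2Cl2, −30 to 0 °C
Reagents that add atoms: N-bromosuccinimide, O=C1CCC(=O)N1Br
Why: Appel-type bromination of the only hydroxyl (primary, allylic) runs under neutral conditions that the aldehyde and the acetonide tolerate.

**Step 11**
Reactants: 16 (3Z)-6-{(4R,5S)-5-[(2S)-4-(bromomethyl)-5-oxo-2,5-dihydrofuran-2-yl]-2,2,4-trimethyl-1,3-dioxolan-4-yl}-3-methylhex-3-enal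
Product: 17 (1(10)Z,4R,5S,6S,7R,8S)-8-hydroxy-4,5-(isopropylidenedioxy)germacra-1(10),11(13)-dien-12,6-olide (8α-OH, 4α,5α-acetonide, trans-fused 6α,12-lactone)
Conditions: CrCl2 (15 mol%), 4CzIPN (2 mol%), diethyl 1,4-dihydro-2,6-dimethylpyridine-3,5-dicarboxylate (Hantzsch ester, 1.5 equiv), degassed DMF (2 mM, 16 added over 12 h), 450 nm LEDs, 25 °C
Reagents that add atoms: none
Why: Proposed new method: a light-driven, chromium-catalysed macrocyclic Nozaki–Hiyama–Kishi-type allylation in which excited 4CzIPN, quenched by the Hantzsch ester, returns trivalent chromium to divalent chromium, which turns the bromomethylbutenolide into an allyl radical and then an allylchromium species (trivalent chromium) that adds through its γ-carbon C7 to the tethered aldehyde in a chair transition state, anti to the C6 substituent (C7 R, trans-lactone) and with the aldehyde chain equatorial (C8 S, 8α-OH), the Hantzsch pyridinium then releasing the alkoxide; the closest known reaction types are the stoichiometric CrCl2 macro-allylation used to close germacranolide rings and intermolecular dual photoredox/chromium carbonyl allylation.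

**Step 12**
Reactants: 18 2-[(tert-butyldiphenylsilyl)oxy]acetaldehyde; 19 ethyl 2-(triphenylphosphoranylidene)propanoate
Product: 20 ethyl (2E)-4-[(tert-butyldiphenylsilyl)oxy]-2-methylbut-2-enoate
Conditions: CH2Cl2, 23 °C
Reagents that add atoms: none
Why: Wittig olefination with the stabilised α-methyl ylide gives the (E)-trisubstituted enoate with high selectivity.

**Step 13**
Reactants: 20 ethyl (2E)-4-[(tert-butyldiphenylsilyl)oxy]-2-methylbut-2-enoate
Product: 21 (2E)-4-[(tert-butyldiphenylsilyl)oxy]-2-methylbut-2-enoic acid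
Conditions: LiOH·H2O, THF/H2O, 23 °C; then 1 M HCl to pH 3
Reagents that add atoms: lithium hydroxide, [Li+].[OH-]
Why: Saponification frees the acid while the silyl ether and the (E)-alkene are unaffected.

**Step 14**
Reactants: 17 (1(10)Z,4R,5S,6S,7R,8S)-8-hydroxy-4,5-(isopropylidenedioxy)germacra-1(10),11(13)-dien-12,6-olide; 21 (2E)-4-[(tert-butyldiphenylsilyl)oxy]-2-methylbut-2-enoic acid
Product: 22 (1(10)Z,4R,5S,6S,7R,8R)-8-{[(2E)-4-(tert-butyldiphenylsilyloxy)-2-methylbut-2-enoyl]oxy}-4,5-(isopropylidenedioxy)germacra-1(10),11(13)-dien-12,6-olide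
Conditions: PPh3, DIAD, toluene, 0 to 23 °C
Reagents that add atoms: none
Why: In the Mitsunobu esterification the carboxylate displaces the alkoxyphosphonium of the 8α-alcohol by SN2, so the ester is installed 8β (C8 R) with clean inversion.

**Step 15**
Reactants: 22 (1(10)Z,4R,5S,6S,7R,8R)-8-{[(2E)-4-(tert-butyldiphenylsilyloxy)-2-methylbut-2-enoyl]oxy}-4,5-(isopropylidenedioxy)germacra-1(10),11(13)-dien-12,6-olide
Product: 23 (1(10)Z,4R,5S,6S,7R,8R)-8-{[(2E)-4-(tert-butyldiphenylsilyloxy)-2-methylbut-2-enoyl]oxy}-4,5-dihydroxygermacra-1(10),11(13)-dien-12,6-olide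
Conditions: 2 M aq. HCl/THF (1:3), 23 °C
Reagents that add atoms: none
Why: Acidic acetonide hydrolysis is done before any oxirane is present, and the primary silyl ether, both esters and the alkenes survive dilute aqueous acid.

**Step 16**
Reactants: 23 (1(10)Z,4R,5S,6S,7R,8R)-8-{[(2E)-4-(tert-butyldiphenylsilyloxy)-2-methylbut-2-enoyl]oxy}-4,5-dihydroxygermacra-1(10),11(13)-dien-12,6-olide
Product: 25 (1(10)Z,4R,5R,6S,7R,8R)-8-{[(2E)-4-(tert-butyldiphenylsilyloxy)-2-methylbut-2-enoyl]oxy}-4,5-epoxygermacra-1(10),11(13)-dien-12,6-olide, via mesylate 24 (not isolated)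
Conditions: MsCl, Et3N, CH2Cl2, −20 °C; then DBU, 0 to 23 °C
Reagents that add atoms: none
Why: Only the secondary C5 hydroxyl is mesylated, and the tertiary C4 hydroxyl then closes the oxirane by intramolecular Williamson substitution with inversion at C5, giving the trans-trisubstituted epoxide (C4 R, C5 R).

**Step 17**
Reactants: 25 (1(10)Z,4R,5R,6S,7R,8R)-8-{[(2E)-4-(tert-butyldiphenylsilyloxy)-2-methylbut-2-enoyl]oxy}-4,5-epoxygermacra-1(10),11(13)-dien-12,6-olide
Product: 26 (1(10)Z,4R,5R,6S,7R,8R)-4,5-epoxy-8-{[(2E)-4-hydroxy-2-methylbut-2-enoyl]oxy}germacra-1(10),11(13)-dien-12,6-olide (CNP0198076.5)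
Conditions: Bu4NF/AcOH (1:1), THF, 0 to 23 °C
Reagents that add atoms: none
Why: Acetic-acid-buffered fluoride desilylation frees the primary allylic alcohol without opening the oxirane or adding to the α-methylene lactone.

**Compound list**
1 | (2Z)-3-methylpent-2-en-4-yn-1-ol | OC/C=C(C)\C#C | starting material
2 | (3Z)-5-bromo-3-methylpent-3-en-1-yne | BrC/C=C(C)\C#C | intermediate
3 | methyl (4S)-2,2-dimethyl-1,3-dioxolane-4-carboxylate (from L-serine) | COC(=O)[C@@H]1COC(C)(C)O1 | starting material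
4 | (4S)-N-methoxy-N,2,2-trimethyl-1,3-dioxolane-4-carboxamide (Weinreb amide) | CON(C)C(=O)[C@@H]1COC(C)(C)O1 | intermediate
5 | 1-[(4S)-2,2-dimethyl-1,3-dioxolan-4-yl]ethan-1-one | CC(=O)[C@@H]1COC(C)(C)O1 | intermediate
6 | (4Z)-1-[(4S)-2,2-dimethyl-1,3-dioxolan-4-yl]-5-methylhept-4-en-6-yn-1-one | C#C/C(C)=C\CCC(=O)[C@@H]1COC(C)(C)O1 | intermediate
7 | (2R,5Z)-2-[(4S)-2,2-dimethyl-1,3-dioxolan-4-yl]-6-methyloct-5-en-7-yn-2-ol | C#C/C(C)=C\CC[C@@](C)(O)[C@@H]1COC(C)(C)O1 | intermediate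
8 | {(4S,5R)-2,2,5-trimethyl-5-[(3Z)-4-methylhex-3-en-5-yn-1-yl]-1,3-dioxolan-4-yl}methanol | C#C/C(C)=C\CC[C@@]1(C)OC(C)(C)O[C@H]1CO | intermediate
9 | (4R,5R)-2,2,5-trimethyl-5-[(3Z)-4-methylhex-3-en-5-yn-1-yl]-1,3-dioxolane-4-carbaldehyde | C#C/C(C)=C\CC[C@@]1(C)OC(C)(C)O[C@H]1C=O | intermediate
10 | methyl prop-2-ynoate | C#CC(=O)OC | starting material
11 | methyl (2Z)-2-(hydroxymethyl)-3-iodoprop-2-enoate | I/C=C(CO)\C(=O)OC | intermediate
12 | methyl (2Z,4S)-4-hydroxy-2-(hydroxymethyl)-4-{(4S,5R)-2,2,5-trimethyl-5-[(3Z)-4-methylhex-3-en-5-yn-1-yl]-1,3-dioxolan-4-yl}but-2-enoate | C#C/C(C)=C\CC[C@@]1(C)OC(C)(C)O[C@H]1[C@@H](O)/C=C(CO)\C(=O)OC | intermediate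
13 | (5S)-3-(hydroxymethyl)-5-{(4S,5R)-2,2,5-trimethyl-5-[(3Z)-4-methylhex-3-en-5-yn-1-yl]-1,3-dioxolan-4-yl}furan-2(5H)-one | C#C/C(C)=C\CC[C@@]1(C)OC(C)(C)O[C@H]1[C@H]2OC(=O)C(CO)=C2 | intermediate
14 | 13 with its hydroxyl as the dicyclohexylborinate and its alkyne converted to the (E)-alkenyl dicyclohexylborane | C1CCCCC1B(C1CCCCC1)/C=C/C(C)=C\CC[C@@]2(C)OC(C)(C)O[C@H]2[C@H]3OC(=O)C(COB(C4CCCCC4)C5CCCCC5)=C3 | intermediate
15 | (3Z)-6-{(4R,5S)-5-[(2S)-4-(hydroxymethyl)-5-oxo-2,5-dihydrofuran-2-yl]-2,2,4-trimethyl-1,3-dioxolan-4-yl}-3-methylhex-3-enal | O=CC/C(C)=C\CC[C@@]1(C)OC(C)(C)O[C@H]1[C@H]2OC(=O)C(CO)=C2 | intermediate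
16 | (3Z)-6-{(4R,5S)-5-[(2S)-4-(bromomethyl)-5-oxo-2,5-dihydrofuran-2-yl]-2,2,4-trimethyl-1,3-dioxolan-4-yl}-3-methylhex-3-enal | O=CC/C(C)=C\CC[C@@]1(C)OC(C)(C)O[C@H]1[C@H]2OC(=O)C(CBr)=C2 | intermediate
17 | (1(10)Z,4R,5S,6S,7R,8S)-8-hydroxy-4,5-(isopropylidenedioxy)germacra-1(10),11(13)-dien-12,6-olide | C=C1C(=O)O[C@H]2[C@H]1[C@@H](O)C/C(C)=C\CC[C@@]3(C)OC(C)(C)O[C@@H]23 | intermediate
18 | 2-[(tert-butyldiphenylsilyl)oxy]acetaldehyde | O=CCO[Si](c1ccccc1)(c1ccccc1)C(C)(C)C | starting material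
19 | ethyl 2-(triphenylphosphoranylidene)propanoate | CCOC(=O)C(C)=P(c1ccccc1)(c1ccccc1)c1ccccc1 | starting material
20 | ethyl (2E)-4-[(tert-butyldiphenylsilyl)oxy]-2-methylbut-2-enoate | CCOC(=O)/C(C)=C/CO[Si](c1ccccc1)(c1ccccc1)C(C)(C)C | intermediate
21 | (2E)-4-[(tert-butyldiphenylsilyl)oxy]-2-methylbut-2-enoic acid | OC(=O)/C(C)=C/CO[Si](c1ccccc1)(c1ccccc1)C(C)(C)C | intermediate
22 | (1(10)Z,4R,5S,6S,7R,8R)-8-{[(2E)-4-(tert-butyldiphenylsilyloxy)-2-methylbut-2-enoyl]oxy}-4,5-(isopropylidenedioxy)germacra-1(10),11(13)-dien-12,6-olide | C=C1C(=O)O[C@H]2[C@H]1[C@H](OC(=O)/C(C)=C/CO[Si](c4ccccc4)(c5ccccc5)C(C)(C)C)C/C(C)=C\CC[C@@]3(C)OC(C)(C)O[C@@H]23 | intermediate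
23 | (1(10)Z,4R,5S,6S,7R,8R)-8-{[(2E)-4-(tert-butyldiphenylsilyloxy)-2-methylbut-2-enoyl]oxy}-4,5-dihydroxygermacra-1(10),11(13)-dien-12,6-olide | C=C1C(=O)O[C@H]2[C@H]1[C@H](OC(=O)/C(C)=C/CO[Si](c4ccccc4)(c5ccccc5)C(C)(C)C)C/C(C)=C\CC[C@@](C)(O)[C@H]2O | intermediate
24 | 5-O-methanesulfonate of 23 (C4 hydroxyl free) | C=C1C(=O)O[C@H]2[C@H]1[C@H](OC(=O)/C(C)=C/CO[Si](c4ccccc4)(c5ccccc5)C(C)(C)C)C/C(C)=C\CC[C@@](C)(O)[C@H]2OS(C)(=O)=O | intermediate
25 | (1(10)Z,4R,5R,6S,7R,8R)-8-{[(2E)-4-(tert-butyldiphenylsilyloxy)-2-methylbut-2-enoyl]oxy}-4,5-epoxygermacra-1(10),11(13)-dien-12,6-olide | C=C1C(=O)O[C@H]2[C@H]1[C@H](OC(=O)/C(C)=C/CO[Si](c4ccccc4)(c5ccccc5)C(C)(C)C)C/C(C)=C\CC[C@@]3(C)O[C@H]23 | intermediate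
26 | (1(10)Z,4R,5R,6S,7R,8R)-4,5-epoxy-8-{[(2E)-4-hydroxy-2-methylbut-2-enoyl]oxy}germacra-1(10),11(13)-dien-12,6-olide (CNP0198076.5) | C=C1C(=O)O[C@H]2[C@H]1[C@H](OC(=O)/C(C)=C/CO)C/C(C)=C\CC[C@@]1(C)O[C@H]21 | target

**Step count and risks**
Total step count: 17 (steps 1, 7, 12 and 13 make the three coupling partners).
Longest linear sequence: 13 steps (3 to 26 through steps 2–6, 8–11 and 14–17).

Steps most likely to fail:

Step 8 (butenolide annulation). The (Z)-iodoacrylate may isomerise on chromium or nickel, and the Felkin ratio on the hindered aldehyde is not certain. The fallback sets out from 9 and comes back at 13. LiC≡CCH2OSi(t-Bu)Me2 (from the silyl ether of propargyl alcohol and n-BuLi, THF, −78 °C) adds to 9 in the same Felkin sense to give propargylic alcohol F1. Hydroxyl-directed trans-hydroalumination with NaAlH2(OCH2CH2OMe)2 followed by I2 gives (Z)-vinyl iodide F2. Carbonylative lactonisation (PdCl2(PPh3)2 cat., CO 1 atm, K2CO3, THF) gives silyl-protected butenolide F3, and Bu4NF/AcOH then frees 13.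

Step 11 (the proposed light-driven macrocyclisation). The allylchromium may be protonated before it finds the aldehyde, the ring may close slowly, or the C8 ratio may be low. The fallback sets out from 16 and comes back at 17. It drops the photocatalytic radical generation and uses the classical stoichiometric Nozaki–Hiyama–Kishi allylation (CrCl2, 6 equiv, THF/DMF, dark, syringe-pump addition to 2 mM), the established two-electron way of closing germacranolide rings. It makes no new compound (F0).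

Step 14 (Mitsunobu inversion at the hindered C8 carbinol). Elimination towards C7 may compete. The fallback sets out from 17 and comes back at 22. Dess–Martin oxidation gives 8-ketone F4. Reduction with NaBH4/CeCl3·7H2O (MeOH, −78 °C), hydride arriving from the α-face anti to the C7–C11 bond, gives 8β-alcohol F5. Acylation with 21 (EDC·HCl, DMAP, CH2Cl2) then gives 22 with retention.

**Further compounds**
F1 | step 8 | (1S)-4-[(tert-butyldimethylsilyl)oxy]-1-{(4S,5R)-2,2,5-trimethyl-5-[(3Z)-4-methylhex-3-en-5-yn-1-yl]-1,3-dioxolan-4-yl}but-2-yn-1-ol | C#C/C(C)=C\CC[C@@]1(C)OC(C)(C)O[C@H]1[C@@H](O)C#CCO[Si](C)(C)C(C)(C)C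
F2 | step 8 | (1S,2Z)-4-[(tert-butyldimethylsilyl)oxy]-3-iodo-1-{(4S,5R)-2,2,5-trimethyl-5-[(3Z)-4-methylhex-3-en-5-yn-1-yl]-1,3-dioxolan-4-yl}but-2-en-1-ol | C#C/C(C)=C\CC[C@@]1(C)OC(C)(C)O[C@H]1[C@@H](O)/C=C(\I)CO[Si](C)(C)C(C)(C)C
F3 | step 8 | (5S)-3-{[(tert-butyldimethylsilyl)oxy]methyl}-5-{(4S,5R)-2,2,5-trimethyl-5-[(3Z)-4-methylhex-3-en-5-yn-1-yl]-1,3-dioxolan-4-yl}furan-2(5H)-one | C#C/C(C)=C\CC[C@@]1(C)OC(C)(C)O[C@H]1[C@H]2OC(=O)C(CO[Si](C)(C)C(C)(C)C)=C2
F0 | step 11 | none | none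
F4 | step 14 | (1(10)Z,4R,5S,6S,7S)-4,5-(isopropylidenedioxy)-8-oxogermacra-1(10),11(13)-dien-12,6-olide | C=C1C(=O)O[C@H]2[C@H]1C(=O)C/C(C)=C\CC[C@@]3(C)OC(C)(C)O[C@@H]23
F5 | step 14 | (1(10)Z,4R,5S,6S,7R,8R)-8-hydroxy-4,5-(isopropylidenedioxy)germacra-1(10),11(13)-dien-12,6-olide | C=C1C(=O)O[C@H]2[C@H]1[C@H](O)C/C(C)=C\CC[C@@]3(C)OC(C)(C)O[C@@H]23
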